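**Retrosynthetic overview**
1. C8=O is made last. It is a C–O bond formed by regioselective hydration of the C7≡C8 alkyne of the C40 polyenyne 25 (new step), so the labile tertiary aldol appears only at the end.
2. 25 comes from two Wittig olefinations on the C10 dialdehyde 22: C11'=C12' with salt 23, then C11=C12 with salt 14.
3. In 14, the C6–O bond and the C6 configuration come from 3-OH-directed epoxidation of enyne 9, followed by oxirane → 5(18)-ene-6-ol isomerisation. 9 comes from Sonogashira coupling of enol triflate 6 with enynol 7. 6 derives from ketoisophorone, and the enzymatic reduction sets C3.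
4. In 23, (R)-α-ionone brings C6'. C2 homologation, C3' oxidation, kinetic enol triflate formation and formate reduction give the 2',4'-diene ring.
5. Rings: both carbocycles are bought (in 1 and 15). The only ring made is the oxirane (step 4), and it is opened again in step 5.

Assumption: fermentation-derived (R)-(+)-α-ionone (≥98% ee, flavour grade) and the C10 dialdehyde 22 are taken as commercial. Positions are given in carotenoid numbering (primed = right half).

**Step 1**
Reactants: 1 ketoisophorone (2,6,6-trimethylcyclohex-2-ene-1,4-dione)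
Product: 3 (4R,6R)-4-hydroxy-2,2,6-trimethylcyclohexanone, via (6R)-levodione 2 (not isolated)
Conditions: old yellow enzyme 2, levodione reductase, NAD+/NADP+ (cat.), glucose dehydrogenase, D-glucose (2.2 equiv), K2HPO4/KH2PO4 buffer pH 7, 30 °C
Reagents that add atoms: none
Why: Known two-enzyme asymmetric reduction cascade in which the ene-reductase saturates the C=C bond and the ketoreductase then reduces only the unhindered carbonyl from one face, which sets the carbinol centre that becomes C3 of the target.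

**Step 2**
Reactants: 3 (4R,6R)-4-hydroxy-2,2,6-trimethylcyclohexanone
Product: 6 (4R)-4-hydroxy-2,6,6-trimethylcyclohex-1-en-1-yl trifluoromethanesulfonate, via trimethylsilyl ether 4 (not isolated), via silylated enol triflate 5 (not isolated)
Conditions: (Me3Si)2NH (0.6 equiv), Me3SiCl (cat.), 40 °C, evaporate; LiN(iPr)2 (1.2 equiv), THF, −78 to 0 °C; PhNTf2, −78 °C to rt; 1 M HCl, THF, 0 °C
Reagents that add atoms: N-phenylbis(trifluoromethanesulfonimide) O=S(=O)(N(c1ccccc1)S(=O)(=O)C(F)(F)F)C(F)(F)F; hexamethyldisilazane C[Si](C)(C)N[Si](C)(C)C (its SiMe3 group is found in 4 and 5 only)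
Why: Enol triflate formation works because the ketone can enolise only towards C5, so a single tetrasubstituted enolate is trapped, while the transient silyl ether shields the alcohol, falls off in the acidic quench and leaves C3 untouched.

**Step 3**
Reactants: 6 hydroxy enol triflate; 7 (E)-3-methylpent-2-en-4-yn-1-ol
Product: 9 (1R)-3,5,5-trimethyl-4-[(3E)-3-methyl-5-(triethylsilyloxy)pent-3-en-1-ynyl]cyclohex-3-en-1-ol, via triethylsilyl ether 8 (not isolated)
Conditions: 7 (1.2 equiv), Et3SiCl (1.2 equiv), Et3N, DMAP (cat.), THF, 0 °C; then 6, Pd(PPh3)4 (5 mol%), CuI (10 mol%), rt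
Reagents that add atoms: chlorotriethylsilane CC[Si](Cl)(CC)CC
Why: Sonogashira coupling of this hindered enol triflate type with terminal enynes is well established, the E geometry of 7 is carried over, and masking the primary allylic alcohol leaves the ring 3-OH as the only free hydroxyl for step 4.

**Step 4**
Reactants: 9 C15 enyne alcohol
Product: 10 (1S,3S,6S)-1,5,5-trimethyl-6-[(3E)-3-methyl-5-(triethylsilyloxy)pent-3-en-1-ynyl]-7-oxabicyclo[4.1.0]heptan-3-ol (oxirane oxygen cis to the 3-OH)
Conditions: VO(acac)2 (5 mol%), tBuOOH (1.5 equiv), toluene, 0 °C to rt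
Reagents that add atoms: tert-butyl hydroperoxide CC(C)(C)OO
Why: In this hydroxyl-directed vanadium-catalysed epoxidation the homoallylic 3-O-vanadium peroxide delivers oxygen to the ring face that bears the 3-OH, which forms the C6–O bond and sets C6 (and C5) cis to C3–OH, while the silylated side-chain alkene has no directing group.

**Step 5**
Reactants: 10 syn-epoxy alcohol
Product: 12 (1R,4S)-1-[(3E)-5-hydroxy-3-methylpent-3-en-1-ynyl]-2,2-dimethyl-6-methylidenecyclohexane-1,4-diol, via silyl-protected diol 11 (not isolated)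
Conditions: LiN(iPr)2 (4 equiv), THF, 0 °C to rt; AcOH to neutral; Bu4NF (1.2 equiv), 0 °C
Reagents that add atoms: none
Why: In this base-induced epoxide-to-allylic-alcohol isomerisation (syn β-elimination) C6 has no β-hydrogen, so only the C5–O bond can break, and the amide takes the unhindered methyl hydrogen, giving the exocyclic methylene with the C6–O bond and its configuration retained before fluoride frees the primary alcohol.

**Step 6**
Reactants: 12 C15 enyne triol
Product: 14 [(2E)-5-[(1R,4S)-1,4-dihydroxy-2,2-dimethyl-6-methylidenecyclohexyl]-3-methylpent-2-en-4-ynyl]triphenylphosphonium bromide, via allylic bromide 13 (not isolated)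
Conditions: CBr4 (1.05 equiv), PPh3 (2.3 equiv), CH2Cl2, −30 °C to rt; salt precipitated with Et2O
Reagents that add atoms: triphenylphosphine c1ccc(cc1)P(c1ccccc1)c1ccccc1; tetrabromomethane BrC(Br)(Br)Br
Why: The neutral Appel reaction activates the primary allylic alcohol far faster than the secondary and the hindered tertiary one, and the excess phosphine quaternises the bromide in the same flask, so no acid meets the ionisable 6-OH.

**Step 7**
Reactants: 15 (R)-α-ionone; 16 triethyl phosphonoacetate
Product: 17 ethyl (2E,4E)-3-methyl-5-[(1R)-2,6,6-trimethylcyclohex-2-en-1-yl]penta-2,4-dienoate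
Conditions: 16, NaH, THF, 0 °C; then 15, rt; (2Z) isomer removed by chromatography
Reagents that add atoms: none
Why: Horner–Wadsworth–Emmons olefination of ionones gives mainly the E trisubstituted dienoate, and the ring stereocentre (later C6') is not part of the reacting system.

**Step 8**
Reactants: 17 C15 dienoate
Product: 18 ethyl (2E,4E)-3-methyl-5-[(1R)-2,6,6-trimethyl-4-oxocyclohex-2-en-1-yl]penta-2,4-dienoate
Conditions: Mn(OAc)3·2H2O (10 mol%), tBuOOH (5 equiv), 3 Å sieves, EtOAc, rt
Reagents that add atoms: tert-butyl hydroperoxide CC(C)(C)OO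
Why: Radical allylic oxidation attacks the ring CH2 next to the trisubstituted alkene, as known for α-ionone derivatives, because the tertiary C6'–H is shielded and deactivated by the dienoate.

**Step 9**
Reactants: 18 ring enone ester
Product: 19 ethyl (2E,4E)-3-methyl-5-[(1S)-2,6,6-trimethyl-4-(trifluoromethylsulfonyloxy)cyclohexa-2,4-dien-1-yl]penta-2,4-dienoate
Conditions: 18 added to KN(SiMe3)2 (1.05 equiv), THF, −78 °C; PhNTf2, −78 to −20 °C; AcOH quench
Reagents that add atoms: N-phenylbis(trifluoromethanesulfonimide) O=S(=O)(N(c1ccccc1)S(=O)(=O)C(F)(F)F)C(F)(F)F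
Why: Kinetic α'-deprotonation of an isophorone-type enone (inverse addition, no excess ketone) gives the cross-conjugated dienolate at C2', and its trapping as the enol triflate fixes the new C2'=C3' double bond without touching C6'–H (the descriptor changes to S by priority only).

**Step 10**
Reactants: 19 dienyl triflate
Product: 20 ethyl (2E,4E)-3-methyl-5-[(1S)-2,6,6-trimethylcyclohexa-2,4-dien-1-yl]penta-2,4-dienoate
Conditions: Pd(OAc)2 (5 mol%), PPh3 (10 mol%), HCO2H (2 equiv), Et3N (3 equiv), DMF, 40 °C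
Reagents that add atoms: none
Why: Palladium-catalysed formate reduction of vinyl triflates (oxidative addition to zerovalent palladium, decarboxylation, reductive elimination) replaces OTf by H with the double bonds left in place.

**Step 11**
Reactants: 20 diene ester
Product: 21 (2E,4E)-3-methyl-5-[(1S)-2,6,6-trimethylcyclohexa-2,4-dien-1-yl]penta-2,4-dien-1-ol
Conditions: iBu2AlH (2.3 equiv), CH2Cl2, −78 °C; aq. potassium sodium tartrate
Reagents that add atoms: none
Why: 1,2-Reduction of a conjugated ester with iBu2AlH gives the allylic alcohol cleanly under non-basic conditions.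

**Step 12**
Reactants: 21 C15 dienol; 22 (2E,4E,6E)-2,7-dimethylocta-2,4,6-trienedial
Product: 24 (2E,4E,6E,8E,10E,12E)-2,7,11-trimethyl-13-[(1S)-2,6,6-trimethylcyclohexa-2,4-dien-1-yl]trideca-2,4,6,8,10,12-hexaenal, via C15 phosphonium bromide 23 (not isolated)
Conditions: PPh3·HBr (1.0 equiv), MeOH, 0 °C to rt, evaporate; 22 (2 equiv), 1,2-epoxybutane, EtOH, 60 °C, dark
Reagents that add atoms: triphenylphosphonium bromide [Br-].c1ccccc1[PH+](c1ccccc1)c1ccccc1 (found in 23 only)
Why: This is the standard carotenoid sequence of salt formation from a dienyl carbinol and Wittig mono-olefination of excess C10 dialdehyde, run with an epoxide as neutral proton scavenger so that C6'–H is not exposed to alkoxide.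

**Step 13**
Reactants: 14 left C15 phosphonium bromide; 24 C25 aldehyde
Product: 25 (3S,6R,6'S)-7,8,2',3'-tetradehydro-γ,ε-carotene-3,6-diol (all-E)
Conditions: 1,2-epoxybutane, EtOH, 60 °C, Ar, dark; all-E isomer crystallised
Reagents that add atoms: none
Why: The Wittig reaction of acetylenic C15 salts with apocarotenals is established, the neutral conditions tolerate both free hydroxyls, and the hindered 11Z isomer relaxes to E at the reaction temperature.

**Step 14**
Reactants: 25 C40 polyenyne diol
Product: 26 (3S,6R,6'S)-3,6-dihydroxy-2',3'-didehydro-7,8-dihydro-γ,ε-caroten-8-one (CNP0261423.1)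
Conditions: (IPr)AuNTf2 [IPr = 1,3-bis(2,6-diisopropylphenyl)imidazol-2-ylidene] (2 mol%), H2O (20 equiv), 1,4-dioxane, 40 °C, Ar, dark, no acid, no silver salt
Reagents that add atoms: water O
Why: Proposed new method: acid-free and silver-free hydration of a carotenoid polyenyne by a cationic carbene complex of monovalent gold, in which the soft Lewis acid binds the only alkyne, the developing positive charge sits on C8 because C8 is conjugated with the polyene while C7 is deactivated by the neighbouring C6–O dipole (the 6-OH can also hydrogen-bond the incoming water), so that water adds at C8, protodeauration at C7 and enol-to-ketone tautomerism give the polyenone, no stereocentre is touched, and the absence of Brønsted acid at 40 °C stops the tertiary aldol from going on to the Meyer–Schuster enone; the closest known reaction type is the gold-catalysed Markovnikov hydration of internal alkynes, 1,3-enynes and propargylic alcohols, which has not been shown on a long polyene.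

**Compound list**
1 | ketoisophorone | CC1=CC(=O)CC(C)(C)C1=O | starting material
2 | (6R)-2,2,6-trimethylcyclohexane-1,4-dione (levodione) | C[C@@H]1CC(=O)CC(C)(C)C1=O | intermediate (not isolated)
3 | (4R,6R)-4-hydroxy-2,2,6-trimethylcyclohexanone | C[C@@H]1C[C@@H](O)CC(C)(C)C1=O | intermediate
4 | (4R,6R)-2,2,6-trimethyl-4-(trimethylsilyloxy)cyclohexanone | C[C@@H]1C[C@@H](O[Si](C)(C)C)CC(C)(C)C1=O | intermediate (not isolated)
5 | (4R)-2,6,6-trimethyl-4-(trimethylsilyloxy)cyclohex-1-en-1-yl triflate | CC1=C(OS(=O)(=O)C(F)(F)F)C(C)(C)C[C@H](O[Si](C)(C)C)C1 | intermediate (not isolated)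
6 | (4R)-4-hydroxy-2,6,6-trimethylcyclohex-1-en-1-yl triflate | CC1=C(OS(=O)(=O)C(F)(F)F)C(C)(C)C[C@H](O)C1 | intermediate
7 | (E)-3-methylpent-2-en-4-yn-1-ol | C#C/C(C)=C/CO | starting material
8 | triethyl[(E)-3-methylpent-2-en-4-ynyloxy]silane | C#C/C(C)=C/CO[Si](CC)(CC)CC | intermediate (not isolated)
9 | (1R)-3,5,5-trimethyl-4-[(3E)-3-methyl-5-(triethylsilyloxy)pent-3-en-1-ynyl]cyclohex-3-en-1-ol | CC1=C(C#C/C(C)=C/CO[Si](CC)(CC)CC)C(C)(C)C[C@H](O)C1 | intermediate
10 | (1S,3S,6S)-syn-epoxy alcohol (oxirane O cis to OH) | C[C@]12C[C@@H](O)CC(C)(C)[C@]1(O2)C#C/C(C)=C/CO[Si](CC)(CC)CC | intermediate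
11 | (1R,4S)-2,2-dimethyl-6-methylidene-1-[(3E)-3-methyl-5-(triethylsilyloxy)pent-3-en-1-ynyl]cyclohexane-1,4-diol | C=C1C[C@@H](O)CC(C)(C)[C@]1(O)C#C/C(C)=C/CO[Si](CC)(CC)CC | intermediate (not isolated)
12 | (1R,4S)-1-[(3E)-5-hydroxy-3-methylpent-3-en-1-ynyl]-2,2-dimethyl-6-methylidenecyclohexane-1,4-diol | C=C1C[C@@H](O)CC(C)(C)[C@]1(O)C#C/C(C)=C/CO | intermediate
13 | (1R,4S)-1-[(3E)-5-bromo-3-methylpent-3-en-1-ynyl]-2,2-dimethyl-6-methylidenecyclohexane-1,4-diol | C=C1C[C@@H](O)CC(C)(C)[C@]1(O)C#C/C(C)=C/CBr | intermediate (not isolated)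
14 | left C15 triphenylphosphonium bromide (1R,4S; 2E) | C=C1C[C@@H](O)CC(C)(C)[C@]1(O)C#C/C(C)=C/C[P+](c1ccccc1)(c1ccccc1)c1ccccc1.[Br-] | intermediate
15 | (R)-α-ionone | CC(=O)/C=C/[C@H]1C(C)=CCCC1(C)C | starting material
16 | triethyl phosphonoacetate | CCOC(=O)CP(=O)(OCC)OCC | starting material
17 | ethyl (2E,4E)-3-methyl-5-[(1R)-2,6,6-trimethylcyclohex-2-en-1-yl]penta-2,4-dienoate | CCOC(=O)/C=C(C)/C=C/[C@H]1C(C)=CCCC1(C)C | intermediate
18 | ethyl (2E,4E)-3-methyl-5-[(1R)-2,6,6-trimethyl-4-oxocyclohex-2-en-1-yl]penta-2,4-dienoate | CCOC(=O)/C=C(C)/C=C/[C@H]1C(C)=CC(=O)CC1(C)C | intermediate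
19 | ethyl (2E,4E)-3-methyl-5-[(1S)-2,6,6-trimethyl-4-(triflyloxy)cyclohexa-2,4-dien-1-yl]penta-2,4-dienoate | CCOC(=O)/C=C(C)/C=C/[C@H]1C(C)=CC(OS(=O)(=O)C(F)(F)F)=CC1(C)C | intermediate
20 | ethyl (2E,4E)-3-methyl-5-[(1S)-2,6,6-trimethylcyclohexa-2,4-dien-1-yl]penta-2,4-dienoate | CCOC(=O)/C=C(C)/C=C/[C@H]1C(C)=CC=CC1(C)C | intermediate
21 | (2E,4E)-3-methyl-5-[(1S)-2,6,6-trimethylcyclohexa-2,4-dien-1-yl]penta-2,4-dien-1-ol | OC/C=C(C)/C=C/[C@H]1C(C)=CC=CC1(C)C | intermediate
22 | (2E,4E,6E)-2,7-dimethylocta-2,4,6-trienedial | O=C/C(C)=C/C=C/C=C(C)/C=O | starting material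
23 | right C15 triphenylphosphonium bromide (1S; 2E,4E) | [Br-].c1ccccc1[P+](c1ccccc1)(c1ccccc1)C/C=C(C)/C=C/[C@H]1C(C)=CC=CC1(C)C | intermediate (not isolated)
24 | C25 hexaenal (all-E, 1S ring centre) | O=C/C(C)=C/C=C/C=C(C)/C=C/C=C(C)/C=C/[C@H]1C(C)=CC=CC1(C)C | intermediate
25 | (3S,6R,6'S)-7,8,2',3'-tetradehydro-γ,ε-carotene-3,6-diol | C=C1C[C@@H](O)CC(C)(C)[C@]1(O)C#C/C(C)=C/C=C/C(C)=C/C=C/C=C(C)/C=C/C=C(C)/C=C/[C@H]1C(C)=CC=CC1(C)C | intermediate
26 | (3S,6R,6'S)-3,6-dihydroxy-2',3'-didehydro-7,8-dihydro-γ,ε-caroten-8-one | C=C1C[C@@H](O)CC(C)(C)[C@]1(O)CC(=O)/C(C)=C/C=C/C(C)=C/C=C/C=C(C)/C=C/C=C(C)/C=C/[C@H]1C(C)=CC=CC1(C)C | target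

**Step count and risks**

Total step count: 14 (each one-flask sequence counted once).
Longest linear sequence: 8 (steps 1–6, 13, 14, or steps 7–14).

*Step 14 (the new step).*
- Gold may scramble or oxidise the polyene.
- The tertiary aldol may dehydrate to the Meyer–Schuster enone.
- Water may add further along the chain.

The fallback uses only known chemistry, sets out from 12 and comes back at 26.
- Ruthenium-catalysed trans-hydrosilylation of the propargylic alcohol ([Cp*Ru(MeCN)3]PF6, (EtO)3SiH, CH2Cl2, 0 °C) places silicon on the alkyne carbon remote from the carbinol. This gives the (7Z)-8-(triethoxysilyl) dienetriol F1.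
- Tamao–Fleming oxidation (H2O2, KF, KHCO3, THF/MeOH) gives the C15 β-hydroxy enone triol F2.
- The Appel protocol of step 6 gives the γ-bromo enone F3 and then the keto phosphonium bromide F4. F4 is the ketone counterpart of the C5 ester salts commonly used on apocarotenals.
- Wittig reaction of F4 with 24 in 1,2-epoxybutane gives 26 directly, so no metal catalyst ever meets the polyene.

*Step 9.* C6'–H is the thermodynamically most acidic proton of 18. Any enolate equilibration would racemise it or move the double bonds into conjugation.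

The fallback avoids strong base, sets out from 18 and comes back at 20.
- Luche reduction (NaBH4, CeCl3·7H2O, MeOH, −20 °C) gives the allylic alcohol F5 as a C3' epimer mixture.
- The Burgess reagent (toluene, 50 °C) removes water by concerted syn elimination. This can only take a C2' hydrogen because C4' is vinylic, and it gives 20.

*Step 6.* The secondary 3-OH may compete with the primary alcohol, and the allylic-propargylic 6-OH may ionise.

The fallback swaps the roles of ylide and aldehyde, sets out from 12 and 24 and comes back at 25.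
- MnO2 (CH2Cl2, rt) oxidises only the primary allylic alcohol of 12, giving the C15 enynal F6.
- NaBH4 (EtOH, 0 °C) reduces 24 to the C25 polyenol F7.
- PPh3·HBr (MeOH/CH2Cl2) converts F7 into the C25 phosphonium bromide F8.
- Wittig reaction of F8 with F6 in 1,2-epoxybutane gives 25.

**Further compounds**
F1 | step 14 | (1R,4S)-1-[(1Z,3E)-5-hydroxy-3-methyl-2-(triethoxysilyl)penta-1,3-dienyl]-2,2-dimethyl-6-methylidenecyclohexane-1,4-diol | C=C1C[C@@H](O)CC(C)(C)[C@]1(O)/C=C(/C(C)=C/CO)[Si](OCC)(OCC)OCC
F2 | step 14 | (3E)-1-[(1R,4S)-1,4-dihydroxy-2,2-dimethyl-6-methylidenecyclohexyl]-5-hydroxy-3-methylpent-3-en-2-one | C=C1C[C@@H](O)CC(C)(C)[C@]1(O)CC(=O)/C(C)=C/CO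
F3 | step 14 | (3E)-5-bromo-1-[(1R,4S)-1,4-dihydroxy-2,2-dimethyl-6-methylidenecyclohexyl]-3-methylpent-3-en-2-one | C=C1C[C@@H](O)CC(C)(C)[C@]1(O)CC(=O)/C(C)=C/CBr
F4 | step 14 | [(2E)-5-[(1R,4S)-1,4-dihydroxy-2,2-dimethyl-6-methylidenecyclohexyl]-3-methyl-4-oxopent-2-enyl]triphenylphosphonium bromide | C=C1C[C@@H](O)CC(C)(C)[C@]1(O)CC(=O)/C(C)=C/C[P+](c1ccccc1)(c1ccccc1)c1ccccc1.[Br-]
F5 | step 9 | ethyl (2E,4E)-5-[(1R)-4-hydroxy-2,6,6-trimethylcyclohex-2-en-1-yl]-3-methylpenta-2,4-dienoate (carbinol epimers) | CCOC(=O)/C=C(C)/C=C/[C@H]1C(C)=CC(O)CC1(C)C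
F6 | step 6 | (2E)-5-[(1R,4S)-1,4-dihydroxy-2,2-dimethyl-6-methylidenecyclohexyl]-3-methylpent-2-en-4-ynal | C=C1C[C@@H](O)CC(C)(C)[C@]1(O)C#C/C(C)=C/C=O
F7 | step 6 | (2E,4E,6E,8E,10E,12E)-2,7,11-trimethyl-13-[(1S)-2,6,6-trimethylcyclohexa-2,4-dien-1-yl]trideca-2,4,6,8,10,12-hexaen-1-ol | OC/C(C)=C/C=C/C=C(C)/C=C/C=C(C)/C=C/[C@H]1C(C)=CC=CC1(C)C
F8 | step 6 | C25 triphenylphosphonium bromide derived from F7 | [Br-].c1ccccc1[P+](c1ccccc1)(c1ccccc1)C/C(C)=C/C=C/C=C(C)/C=C/C=C(C)/C=C/[C@H]1C(C)=CC=CC1(C)C
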